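The earlier runs and the new flask stem from a simulated flask on assumed constants.

Over the last 5.00 min of Wednesday's run, the fraction of the charge not yet target read 62.0% and then 51.0%. I call this the open fraction. Its logarithm fell at 0.0391 /min, and over the same span of Monday's run at 0.0454 /min. I took the mean of these readings, 0.0422 /min, as the closing constant: the gain of target per minute divided by the open fraction, an apparent pseudo-first-order constant. Dividing Monday's rate by Wednesday's removes time and leaves 1.16, for a charge 2.24 times as large. I therefore treated the charge as the setting not worth changing and turned to the clock.

| flask | starting material | remark | time |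
|---|---|---|---|
| Wednesday's | 0.67 M | run made earlier |  |
| Monday's | 1.5 M | run made earlier |  |
| amber | 1.0 M |  | 25 min |
| blue | 1.0 M |  | 20 min |

| run | time / min | starting material / % | target / % | intermediate B / % | intermediate A / % |
|---|---|---|---|---|---|
| Wednesday's | 1.33 | 85 | 0 | 3 | 12 |
| Wednesday's | 4.00 | 57 | 1 | 8 | 39 |
| Wednesday's | 6.00 | 46 | 2 | 9 | 40 |
| Wednesday's | 10.0 | 31 | 10 | 21 | 42 |
| Wednesday's | 15.0 | 12 | 22 | 29 | 39 |
| Wednesday's | 20.0 | 6 | 38 | 26 | 30 |
| Wednesday's | 25.0 | 2 | 49 | 23 | 21 |
| Monday's | 3.00 | 65 | 0 | 2 | 29 |
| Monday's | 6.00 | 45 | 3 | 9 | 40 |
| Monday's | 10.0 | 25 | 9 | 21 | 43 |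
| Monday's | 15.0 | 16 | 23 | 24 | 35 |
| Monday's | 20.0 | 6 | 36 | 24 | 28 |
| Monday's | 25.0 | 6 | 49 | 23 | 19 |

(standard deviation of a reading: 1.5 percentage points)

- which of these there is most of at the end, counted by the starting material in it, amber (starting material / target / intermediate A / intermediate B)
- which of these there is most of at the end, counted by the starting material in it, blue (starting material / target / intermediate A / intermediate B)
- how much there is at the end of the one of these that leads, in percent of the starting material charged: amber
- how much there is at the end of the one of these that leads, in percent of the starting material charged: blue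

- the numbers in the tables scatter with a standard deviation of 1.5 percentage points
- a reading or a percentage of target counts all its forms, free or not

Amber and blue have the same charge, 1.0 M, and differ in time, 25 min against 20 min. The two runs read a mean open fraction of 0.510 at 25 min and 0.630 at 20 min. So I committed to target at 0.490 of the charge for amber and 0.370 for blue. In blue, that stands ahead of the mean reading for intermediate A, 0.290. The extra 5.00 min multiply the open fraction by 0.810, so I would run amber's time.

The forecast gave target at 49% for amber and target at 37% for blue, holding that “the profile does not depend on concentration”.

Amber gave target at 50.1%, and blue gave target at 36.5%. From Wednesday's run, changing the charge to blue's left target at 50.1%, while changing the time to blue's took it to 36.3%. Applied to blue's open fraction, 63.5%, the closing constant gives amber's target as 0.486 of the charge.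

    starting material → intermediate A (k = 0.00219 /s)
    crystals ⇌ target, rate k2*(cs2 - [target]) while solid is left; crystals form when [target] > cs2 (solubility = 19.0 mM, k = 0.0178 /s)
    intermediate B ⇌ target (K = 1.60, k = 0.00208 /s)
    starting material + intermediate A → side product (k = 1.01 × 10⁻⁴ /M/s)
    intermediate A → intermediate B (k = 0.00151 /s)

A neighbouring flask is amber read at 40 min. The closing constant, applied to amber's open fraction over the further 15.0 min, gives target at 0.735 of the charge. The computed flask holds 78.3%.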